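**Retrosynthetic overview**

1. Numbering used throughout: tetrahydrofuran ring O1, C2 (bears the 3,4,5-trimethoxyphenyl group), C3 (bears CH2OH), C4, C5; Cα is the carbinol carbon on C4 (bears the 3,4-dimethoxyphenyl group). The route rests on the chain C5–C4–C3–CH2OH being a butenolide in reduced form: acetal carbon = C5, β-carbon = C4, α-carbon = C3, lactone carbonyl = CH2OH.
2. Cα–OH comes from hydride reduction of a C4 aryl ketone. The C4 configuration comes from base epimerisation of that ketone from 3,4-cis to all-trans. The ketone comes from a dithiane.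
3. The tetrahydrofuran is the only ring the route builds. It closes by O1–C2 bond formation (the C5 hydroxyl onto the C2 benzylic cation) after LiAlH4 has opened the lactone; the butenolide ring is a sacrificial template.
4. Key disconnection: Cα–C4 by conjugate addition of lithiated 2-(3,4-dimethoxyphenyl)-1,3-dithiane to (5S)-5-(d-menthyloxy)furan-2(5H)-one, and C2–C3 by aldol trapping of the lactone enolate with 3,4,5-trimethoxybenzaldehyde.
5. The dithiane comes from 3,4-dimethoxybenzaldehyde; the butenolide comes from furfural (photo-oxygenation) and (+)-menthol.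

Key step: step 4

Assumption: the aldol in step 4 is taken to give both epimers at the trimethoxybenzylic carbinol carbon; they are carried on together because that centre is ionised and reset in step 6.

**Route**

Step 1
Reactants: 1 3,4-dimethoxybenzaldehyde
Product: 2 2-(3,4-dimethoxyphenyl)-1,3-dithiane
Conditions: HS(CH2)3SH, BF3·OEt2 (cat.), CH2Cl2, 0 °C to rt
Reagents that add atoms: propane-1,3-dithiol, SCCCS
Why: Lewis-acid-catalysed dithioacetalisation of an aromatic aldehyde, which should proceed cleanly and creates no stereocentre.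

Step 2
Reactants: 3 furfural
Product: 5 5-hydroxyfuran-2(5H)-one (racemic), via furan endoperoxide 4 (not isolated)
Conditions: O2, hν (visible), methylene blue (cat.), MeOH, rt
Reagents that add atoms: dioxygen (as singlet oxygen), O=O
Why: Dye-sensitised singlet-oxygen [4+2] cycloaddition to the furan gives endoperoxide 4, whose methanolysis expels the formyl carbon as methyl formate and leaves the hydroxybutenolide (furan photo-oxygenation); the hemiacetal carbon is racemic and is resolved in step 3.

Step 3
Reactants: 5 5-hydroxyfuran-2(5H)-one; 6 (+)-menthol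
Product: 8 (5S)-5-{[(1S,2R,5S)-2-isopropyl-5-methylcyclohexyl]oxy}furan-2(5H)-one [(5S)-5-(d-menthyloxy)furan-2(5H)-one], via (5R) acetal epimer 7 (not isolated)
Conditions: TsOH·H2O (cat.), toluene, reflux (Dean–Stark); crystallisation from hexane, mother liquor re-equilibrated with acid and recrystallised
Reagents that add atoms: none
Why: Acid-catalysed acetalisation of the pseudo-acid hydroxyl with (+)-menthol gives both C5 epimers, which interconvert under acid, so crystallisation of the (5S) epimer should drain the (5R) epimer 7 into it (crystallisation-driven epimer equilibration); the menthyl centres decide which epimer crystallises.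

Step 4
Reactants: 2 2-(3,4-dimethoxyphenyl)-1,3-dithiane; 8 (5S)-5-(d-menthyloxy)furan-2(5H)-one; 9 3,4,5-trimethoxybenzaldehyde
Product: 12 (3R,4S,5S)-4-[2-(3,4-dimethoxyphenyl)-1,3-dithian-2-yl]-3-[hydroxy(3,4,5-trimethoxyphenyl)methyl]-5-(d-menthyloxy)dihydrofuran-2(3H)-one (carbinol epimers), via lithiated dithiane 10 (not isolated), via lithium lactone enolate 11 (not isolated)
Conditions: 2, n-BuLi, THF, −78 to −20 °C; then 8, −78 °C; then 9, −78 °C; AcOH quench at −78 °C
Reagents that add atoms: none
Why: n-BuLi deprotonates 2 to the sulfur-stabilised benzylic anion 10, which adds in Michael fashion to the β-carbon of butenolide 8 to give lithium enolate 11, and 11 then adds to aldehyde 9 in an aldol reaction, so the Cα–C4 and C2–C3 bonds of the target form in one flask. The closest known reaction type is the tandem conjugate addition–aldol of lithiated dithioacetals on 5-alkoxyfuran-2(5H)-ones. No ring is closed in this step; the lactone ring is carried unchanged and is opened in step 5. The new centre at lactone C4 is controlled by the C5 menthyloxy group (the anion enters anti to it), and the new centre at lactone C3 is controlled in turn by the C4 dithianyl group (the aldehyde enters anti to it), so a trans,trans lactone should result; the carbinol carbon is not controlled and need not be. The step needs 1,4- rather than 1,2-addition, which the soft, delocalised aryl dithiane anion at low temperature secures, and it needs the aldolate to survive to the quench, which protonation with AcOH at −78 °C secures.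

Step 5
Reactants: 12 tandem adduct (carbinol epimers)
Product: 14 (2S,3S)-2-[2-(3,4-dimethoxyphenyl)-1,3-dithian-2-yl]-3-[hydroxy(3,4,5-trimethoxyphenyl)methyl]butane-1,4-diol (carbinol epimers), via ring-opened aldehyde 13 (not isolated)
Conditions: LiAlH4, THF, 0 °C to rt; then H2O
Reagents that add atoms: none
Why: Hydride reduction of a γ-alkoxy lactone to a 1,4-diol: the lactone carbonyl becomes the C3 hydroxymethyl, the hemiacetal freed on ring opening loses menthol to give aldehyde 13, and this is reduced to the C5 hydroxymethyl; the dithiane and the two set stereocentres are untouched.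

Step 6
Reactants: 14 triol (carbinol epimers)
Product: 16 [(2R,3S,4S)-4-[2-(3,4-dimethoxyphenyl)-1,3-dithian-2-yl]-2-(3,4,5-trimethoxyphenyl)tetrahydrofuran-3-yl]methanol, via trimethoxybenzylic cation 15 (not isolated)
Conditions: BF3·OEt2 (0.2 equiv), CH2Cl2, −40 to 0 °C; Et3N quench
Reagents that add atoms: none
Why: Cationic cycloetherification: either carbinol epimer ionises to the same benzylic cation 15, the C5 hydroxyl is the only one that can close a five-membered ring onto it, and the aryl group should settle on the face opposite the cis-disposed C3 and C4 substituents, setting C2 as R.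

Step 7
Reactants: 16 tetrahydrofuran alcohol
Product: 17 tert-butyl{[(2R,3S,4S)-4-[2-(3,4-dimethoxyphenyl)-1,3-dithian-2-yl]-2-(3,4,5-trimethoxyphenyl)tetrahydrofuran-3-yl]methoxy}dimethylsilane
Conditions: TBSCl, imidazole, DMF, rt
Reagents that add atoms: tert-butyldimethylsilyl chloride, CC(C)(C)[Si](C)(C)Cl
Why: Imidazole-promoted silylation of a primary alcohol; the ether keeps the C3 hydroxymethyl from closing a bicyclic hemiketal onto the cis ketone unmasked next, which would hold C4 in the wrong configuration.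

Step 8
Reactants: 17 silyl ether dithiane
Product: 18 (2R,3S,4S)-3-{[tert-butyl(dimethyl)silyl]oxymethyl}-4-(3,4-dimethoxybenzoyl)-2-(3,4,5-trimethoxyphenyl)tetrahydrofuran (3,4-cis ketone)
Conditions: Hg(ClO4)2, CaCO3, THF/H2O (5:1), 0 °C to rt
Reagents that add atoms: water, O
Why: Mercury-assisted dithioacetal hydrolysis: thiophilic divalent mercury should cleave the dithiane to the aryl ketone without oxidising the electron-rich rings, and the CaCO3 buffer protects the silyl ether and the benzylic ring ether.

Step 9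
Reactants: 18 3,4-cis ketone
Product: 20 (2R,3S,4R)-3-{[tert-butyl(dimethyl)silyl]oxymethyl}-4-(3,4-dimethoxybenzoyl)-2-(3,4,5-trimethoxyphenyl)tetrahydrofuran (all-trans ketone), via ketone enol 19 (not isolated)
Conditions: DBU (0.3 equiv), toluene, rt to 40 °C
Reagents that add atoms: none
Why: Base-mediated epimerisation: reversible deprotonation at C4 (through enol/enolate 19) should move the aroyl group from the face it shares with the C3 substituent to the opposite face, giving the thermodynamically preferred 2,3-trans,3,4-trans ring; C2 and C3 carry no acidic hydrogen and keep their configuration.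

Step 10
Reactants: 20 all-trans ketone
Product: 21 (S)-(3,4-dimethoxyphenyl)[(2R,3S,4R)-3-{[tert-butyl(dimethyl)silyl]oxymethyl}-2-(3,4,5-trimethoxyphenyl)tetrahydrofuran-4-yl]methanol
Conditions: LiBH(s-Bu)3, THF, −78 °C; then H2O
Reagents that add atoms: none
Why: Felkin–Anh reduction: the bulky hydride should attack anti to the more substituted ring bond C4–C3, with C4–H on the aryl side, which is also the face exposed if lithium bridges the carbonyl oxygen and O1, giving the (S) carbinol.

Step 11
Reactants: 21 silyl-protected carbinol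
Product: 22 (S)-(3,4-dimethoxyphenyl)[(3R,4S,5R)-4-(hydroxymethyl)-5-(3,4,5-trimethoxyphenyl)tetrahydrofuran-3-yl]methanol (target; αS,2R,3S,4R in the numbering above)
Conditions: TBAF, THF, 0 °C to rt
Reagents that add atoms: none
Why: Fluoride desilylation under non-acidic conditions, so the ionisable dimethoxybenzylic alcohol keeps its configuration.

**Compound list**

1 | 3,4-dimethoxybenzaldehyde | COc1ccc(C=O)cc1OC | starting material
2 | 2-(3,4-dimethoxyphenyl)-1,3-dithiane | COc1ccc(C2SCCCS2)cc1OC | intermediate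
3 | furfural | O=Cc1ccco1 | starting material
4 | furan endoperoxide (2,3,7-trioxabicyclo[2.2.1]hept-5-ene-1-carbaldehyde, racemic) | O=CC12OOC(C=C1)O2 | intermediate
5 | 5-hydroxyfuran-2(5H)-one (racemic) | O=C1C=CC(O)O1 | intermediate
6 | (+)-menthol, (1S,2R,5S) | CC(C)[C@H]1CC[C@H](C)C[C@@H]1O | starting material
7 | (5R)-5-(d-menthyloxy)furan-2(5H)-one | O=C1C=C[C@H](O[C@H]2C[C@@H](C)CC[C@@H]2C(C)C)O1 | intermediate
8 | (5S)-5-(d-menthyloxy)furan-2(5H)-one | O=C1C=C[C@@H](O[C@H]2C[C@@H](C)CC[C@@H]2C(C)C)O1 | intermediate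
9 | 3,4,5-trimethoxybenzaldehyde | COc1cc(C=O)cc(OC)c1OC | starting material
10 | 2-lithio-2-(3,4-dimethoxyphenyl)-1,3-dithiane | COc1ccc(C2([Li])SCCCS2)cc1OC | intermediate
11 | lithium enolate of (4S,5S)-4-[2-(3,4-dimethoxyphenyl)-1,3-dithian-2-yl]-5-(d-menthyloxy)dihydrofuran-2(3H)-one | [Li]OC1=C[C@H](C2(c3ccc(OC)c(OC)c3)SCCCS2)[C@@H](O[C@H]2C[C@@H](C)CC[C@@H]2C(C)C)O1 | intermediate
12 | (3R,4S,5S)-4-[2-(3,4-dimethoxyphenyl)-1,3-dithian-2-yl]-3-[hydroxy(3,4,5-trimethoxyphenyl)methyl]-5-(d-menthyloxy)dihydrofuran-2(3H)-one, carbinol epimers | O=C1O[C@H](O[C@H]2C[C@@H](C)CC[C@@H]2C(C)C)[C@@H](C2(c3ccc(OC)c(OC)c3)SCCCS2)[C@@H]1C(O)c1cc(OC)c(OC)c(OC)c1 | intermediate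
13 | (2S,3S)-2-[2-(3,4-dimethoxyphenyl)-1,3-dithian-2-yl]-4-hydroxy-3-(hydroxymethyl)-4-(3,4,5-trimethoxyphenyl)butanal, carbinol epimers | O=C[C@@H](C1(c2ccc(OC)c(OC)c2)SCCCS1)[C@@H](CO)C(O)c1cc(OC)c(OC)c(OC)c1 | intermediate
14 | (2S,3S)-2-[2-(3,4-dimethoxyphenyl)-1,3-dithian-2-yl]-3-[hydroxy(3,4,5-trimethoxyphenyl)methyl]butane-1,4-diol, carbinol epimers | OC[C@@H](C1(c2ccc(OC)c(OC)c2)SCCCS1)[C@@H](CO)C(O)c1cc(OC)c(OC)c(OC)c1 | intermediate
15 | trimethoxybenzylic cation derived from 14 | OC[C@@H](C1(c2ccc(OC)c(OC)c2)SCCCS1)[C@@H](CO)[CH+]c1cc(OC)c(OC)c(OC)c1 | intermediate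
16 | [(2R,3S,4S)-4-[2-(3,4-dimethoxyphenyl)-1,3-dithian-2-yl]-2-(3,4,5-trimethoxyphenyl)tetrahydrofuran-3-yl]methanol | COc1ccc(C2([C@@H]3CO[C@@H](c4cc(OC)c(OC)c(OC)c4)[C@@H]3CO)SCCCS2)cc1OC | intermediate
17 | tert-butyldimethylsilyl ether of 16 | COc1ccc(C2([C@@H]3CO[C@@H](c4cc(OC)c(OC)c(OC)c4)[C@@H]3CO[Si](C)(C)C(C)(C)C)SCCCS2)cc1OC | intermediate
18 | (2R,3S,4S)-3-{[tert-butyl(dimethyl)silyl]oxymethyl}-4-(3,4-dimethoxybenzoyl)-2-(3,4,5-trimethoxyphenyl)tetrahydrofuran | COc1ccc(C(=O)[C@@H]2CO[C@@H](c3cc(OC)c(OC)c(OC)c3)[C@@H]2CO[Si](C)(C)C(C)(C)C)cc1OC | intermediate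
19 | C4 enol of ketone 18/20 (present as its DBU-H+ enolate) | COc1ccc(C(O)=C2CO[C@@H](c3cc(OC)c(OC)c(OC)c3)[C@@H]2CO[Si](C)(C)C(C)(C)C)cc1OC | intermediate
20 | (2R,3S,4R)-3-{[tert-butyl(dimethyl)silyl]oxymethyl}-4-(3,4-dimethoxybenzoyl)-2-(3,4,5-trimethoxyphenyl)tetrahydrofuran | COc1ccc(C(=O)[C@H]2CO[C@@H](c3cc(OC)c(OC)c(OC)c3)[C@@H]2CO[Si](C)(C)C(C)(C)C)cc1OC | intermediate
21 | (S)-(3,4-dimethoxyphenyl)[(2R,3S,4R)-3-{[tert-butyl(dimethyl)silyl]oxymethyl}-2-(3,4,5-trimethoxyphenyl)tetrahydrofuran-4-yl]methanol | COc1ccc([C@@H](O)[C@H]2CO[C@@H](c3cc(OC)c(OC)c(OC)c3)[C@@H]2CO[Si](C)(C)C(C)(C)C)cc1OC | intermediate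
22 | (S)-(3,4-dimethoxyphenyl)[(3R,4S,5R)-4-(hydroxymethyl)-5-(3,4,5-trimethoxyphenyl)tetrahydrofuran-3-yl]methanol | COc1ccc([C@@H](O)[C@H]2CO[C@@H](c3cc(OC)c(OC)c(OC)c3)[C@@H]2CO)cc1OC | target

**Step count and risks**

Total step count: 11. Longest linear sequence: 10 steps (steps 2 to 11, from furfural 3); step 1 is a one-step branch that joins at step 4.

Steps most likely to fail:

1. Step 4. What may go wrong: the crowded enolate 11 does not hold the aldehyde (the aldolate reverts before the quench, or the enolate is protonated), so the second bond is not formed in the same flask. Fallback, setting out from 2 and 8 and coming back at 12: the conjugate addition is run alone and enolate 11 is quenched with AcOH to give the Michael adduct (4S,5S)-4-[2-(3,4-dimethoxyphenyl)-1,3-dithian-2-yl]-5-(d-menthyloxy)dihydrofuran-2(3H)-one F1. LiN(SiMe3)2 (2.2 equiv, THF, −78 °C) re-forms 11, which is C-acylated irreversibly with 3,4,5-trimethoxybenzoyl chloride to the keto lactone (3R,4S,5S)-4-[2-(3,4-dimethoxyphenyl)-1,3-dithian-2-yl]-5-(d-menthyloxy)-3-(3,4,5-trimethoxybenzoyl)dihydrofuran-2(3H)-one F2; its doubly activated C3 should settle trans to the dithianyl group. NaBH4 (MeOH/THF, −20 °C) then reduces the aryl ketone to the carbinol epimers 12.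

2. Step 6. What may go wrong: the benzylic cation is intercepted by the neighbouring electron-rich dimethoxyphenyl ring (six-membered Friedel–Crafts closure) or held by a dithiane sulfur, instead of being taken by the C5 hydroxyl. Fallback, setting out from 14 and coming back at 18: the ketone is unmasked before any cation is made, so that sulfur is gone and the neighbouring ring is a deactivated aroyl ring. Both primary hydroxyls are silylated (TBSCl 2.2 equiv, imidazole, CH2Cl2, 0 °C) to give the bis-silyl ether of 14 F3. Hg(ClO4)2/CaCO3 in aqueous THF then gives (2S,3S)-2,3-bis{[tert-butyl(dimethyl)silyl]oxymethyl}-1-(3,4-dimethoxyphenyl)-4-hydroxy-4-(3,4,5-trimethoxyphenyl)butan-1-one F4; any cyclic hemiketal between its carbinol and ketone feeds the same cation. TMSOTf (cat., CH2Cl2, −78 °C) ionises the benzylic alcohol to the keto benzylic cation F5; the C5 silyl ether oxygen closes the five-membered ring and sheds its silyl group, while the C3 silyl ether could only close a four-membered ring and stays, so 18 should result directly.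

3. Step 10. What may go wrong: poor facial selectivity in hydride delivery, the two ring bonds at C4 being too alike for substrate control. Fallback, setting out from 20 and coming back at 21: reagent-controlled Corey–Bakshi–Shibata reduction with (R)-2-methyl-CBS-oxazaborolidine (cat.) and BH3·SMe2 in THF at −20 °C, in which the aryl group acts as the large substituent and the (S) carbinol 21 is expected; no new compound is made.

**Further compounds**

F1 | step 4 | (4S,5S)-4-[2-(3,4-dimethoxyphenyl)-1,3-dithian-2-yl]-5-(d-menthyloxy)dihydrofuran-2(3H)-one | O=C1C[C@H](C2(c3ccc(OC)c(OC)c3)SCCCS2)[C@@H](O[C@H]2C[C@@H](C)CC[C@@H]2C(C)C)O1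
F2 | step 4 | (3R,4S,5S)-4-[2-(3,4-dimethoxyphenyl)-1,3-dithian-2-yl]-5-(d-menthyloxy)-3-(3,4,5-trimethoxybenzoyl)dihydrofuran-2(3H)-one | O=C1O[C@H](O[C@H]2C[C@@H](C)CC[C@@H]2C(C)C)[C@@H](C2(c3ccc(OC)c(OC)c3)SCCCS2)[C@@H]1C(=O)c1cc(OC)c(OC)c(OC)c1
F3 | step 6 | bis(tert-butyldimethylsilyl) ether of 14 at both primary hydroxyls, carbinol epimers | COc1ccc(C2([C@H](CO[Si](C)(C)C(C)(C)C)[C@@H](CO[Si](C)(C)C(C)(C)C)C(O)c3cc(OC)c(OC)c(OC)c3)SCCCS2)cc1OC
F4 | step 6 | (2S,3S)-2,3-bis{[tert-butyl(dimethyl)silyl]oxymethyl}-1-(3,4-dimethoxyphenyl)-4-hydroxy-4-(3,4,5-trimethoxyphenyl)butan-1-one, carbinol epimers | COc1ccc(C(=O)[C@H](CO[Si](C)(C)C(C)(C)C)[C@@H](CO[Si](C)(C)C(C)(C)C)C(O)c2cc(OC)c(OC)c(OC)c2)cc1OC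
F5 | step 6 | keto benzylic cation derived from F4 | COc1ccc(C(=O)[C@H](CO[Si](C)(C)C(C)(C)C)[C@@H](CO[Si](C)(C)C(C)(C)C)[CH+]c2cc(OC)c(OC)c(OC)c2)cc1OC
F0 | step 10 | none | none
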